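**Plan**

- Retrosynthesis: cut the ring-A bond C1–C8a (reductive Heck), then C4a–C4 (conjugate addition of the ring-A tether), then the side-chain bond C2′–C3′ (B-alkyl Suzuki), then the ring-B bonds C4a–C5 and C6–C7 (Diels–Alder).
- Forward: ring B by Diels–Alder, side chain on C5, enone, tether on C4a, enol triflate at C8a, ring A by 6-exo carbopalladation with hydride capture, then acetate, C7 oxygenation and unmasking.
- Enabling feature: C1 is a quaternary carbon bearing CH3 and CH2O, bonded to sp2 C8a of the ring-B enone (C8=O, C4a=C8a), while C4a carries C4–C3–C2. A C8a–palladium bond adding across a CH2=C(CH2OSi) alkene on C2, with hydride delivered to the exocyclic CH2, leaves exactly this array.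
- Stereochemistry: C5 from the catalytic enantioselective Diels–Alder step (the C6 centre set with it is erased in step 21); C1 from the chiral bisphosphine in the Heck step; the E alkene from syn-hydrozirconation.

Key step: step 18

Remark on names: ring positions are cited with the naphthalene locants of the target (C1 to C8a) and side-chain carbons are primed. "Side chain" stands for (E)-3-methyl-5-(trityloxy)pent-3-en-1-yl (Tr = triphenylmethyl). "Tether" stands for 2-[2-(3-{[tert-butyl(dimethyl)silyl]oxy}prop-1-en-2-yl)-1,3-dioxolan-2-yl]ethyl.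

Assumption: the (R)-oxazaborolidinium catalyst of step 2 is taken to give the configurations drawn; if its sense of induction proves opposite, the mirror-image catalyst is used and nothing else changes.

**Route**

Step 1
Reactants: 1 but-3-en-2-one
Product: 2 2-[(triisopropylsilyl)oxy]buta-1,3-diene
Conditions: i-Pr3SiOTf, Et3N, Et2O, 0 to 25 °C
Reagents that add atoms: triisopropylsilyl trifluoromethanesulfonate, CC(C)[Si](C(C)C)(C(C)C)OS(=O)(=O)C(F)(F)F
Why: Soft enolisation and O-silylation of a methyl ketone (silyl enol ether formation) is the standard entry to 2-silyloxydienes, and only the methyl group can be deprotonated.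

Step 2
Reactants: 2 2-[(triisopropylsilyl)oxy]buta-1,3-diene; 3 (E)-2-methylbut-2-enal
Product: 4 (1S,6S)-1,6-dimethyl-4-[(triisopropylsilyl)oxy]cyclohex-3-ene-1-carbaldehyde
Conditions: (R)-1-(2-methylphenyl)-3,3-diphenyltetrahydro-1H,3H-pyrrolo[1,2-c][1,3,2]oxazaborole·HN(SO2CF3)2 (20 mol%), CH2Cl2, −78 to −40 °C
Reagents that add atoms: none
Why: Enantioselective Diels–Alder reaction under chiral cationic boron Lewis-acid catalysis, in which the silyloxy-activated CH2 terminus of the diene bonds to the β-carbon of the enal, suprafacial addition to the (E)-enal places the two methyl groups cis, and shielding of one face of the bound enal by the catalyst sets the quaternary carbon that becomes C5.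

Step 3
Reactants: 4 (1S,6S)-1,6-dimethyl-4-[(triisopropylsilyl)oxy]cyclohex-3-ene-1-carbaldehyde
Product: 5 {[(4R,5S)-4-ethenyl-4,5-dimethylcyclohex-1-en-1-yl]oxy}triisopropylsilane
Conditions: Ph3PCH3Br, KN(SiMe3)2, THF, 0 to 25 °C
Reagents that add atoms: methyltriphenylphosphonium bromide, C[P+](c1ccccc1)(c1ccccc1)c1ccccc1.[Br-]
Why: Wittig methylenation of a non-enolisable neopentyl aldehyde should proceed cleanly, the silyl enol ether being inert to the ylide and no stereocentre being touched.

Step 4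
Reactants: 6 but-2-yn-1-ol
Product: 7 but-2-yn-1-yl trityl ether
Conditions: Ph3CCl, Et3N, DMAP (cat.), CH2Cl2, 25 °C
Reagents that add atoms: chlorotriphenylmethane, ClC(c1ccccc1)(c1ccccc1)c1ccccc1
Why: Tritylation of a primary alcohol gives an ether that is stable to base, fluoride and organometallic reagents and is removed by dilute acid in the last step.

Step 5
Reactants: 7 but-2-yn-1-yl trityl ether
Product: 9 (E)-3-iodobut-2-en-1-yl trityl ether, via alkenylzirconocene chloride 8 (not isolated)
Conditions: Cp2Zr(H)Cl (1.5 equiv), THF, 25 to 40 °C; then I2, 0 °C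
Reagents that add atoms: iodine, II
Why: Hydrozirconation–iodination adds Zr–H syn across the alkyne with zirconium settling on the less hindered, methyl-bearing carbon, and iodinolysis with retention fixes the E geometry of the future C3′=C4′ bond.

Step 6
Reactants: 5 {[(4R,5S)-4-ethenyl-4,5-dimethylcyclohex-1-en-1-yl]oxy}triisopropylsilane; 9 (E)-3-iodobut-2-en-1-yl trityl ether
Product: 11 triisopropyl{[(4S,5S)-4,5-dimethyl-4-(side chain)cyclohex-1-en-1-yl]oxy}silane, via alkyl-9-BBN adduct 10 (not isolated)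
Conditions: 9-BBN (1.3 equiv), THF, 0 to 25 °C; then 9, PdCl2(dppf) (5 mol%), AsPh3 (5 mol%), Cs2CO3, DMF/H2O, 25 °C
Reagents that add atoms: none
Why: B-alkyl Suzuki–Miyaura coupling, in which 9-BBN hydroborates the monosubstituted vinyl group at its terminus far faster than the hindered silyl enol ether and the alkylborane couples with the alkenyl iodide with retention of alkene geometry.

Step 7
Reactants: 11 triisopropyl{[(4S,5S)-4,5-dimethyl-4-(side chain)cyclohex-1-en-1-yl]oxy}silane
Product: 12 (4R,5S)-4,5-dimethyl-4-(side chain)cyclohex-2-en-1-one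
Conditions: Pd(OAc)2 (1.1 equiv), DMSO, 40 °C
Reagents that add atoms: none
Why: Saegusa–Ito oxidation, in which palladation of the silyl enol ether at C8a is followed by β-hydride elimination from C4a, the only carbon that can supply a β-hydrogen, so the C4a=C8a enone forms regiospecifically.

Step 8
Reactants: 13 2,2-dimethyl-1,3-dioxane-4,6-dione; 14 3-chloropropanoyl chloride
Product: 16 methyl 5-chloro-3-oxopentanoate, via acylated dioxanedione 15 (not isolated)
Conditions: pyridine, CH2Cl2, 0 to 25 °C; then MeOH, reflux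
Reagents that add atoms: methanol, CO
Why: C-acylation of the cyclic malonate followed by methanolysis with loss of acetone and carbon dioxide is the standard β-keto ester synthesis.

Step 9
Reactants: 16 methyl 5-chloro-3-oxopentanoate
Product: 17 methyl 2-[2-(2-chloroethyl)-1,3-dioxolan-2-yl]acetate
Conditions: HOCH2CH2OH, TsOH (cat.), benzene, reflux with azeotropic removal of water
Reagents that add atoms: ethane-1,2-diol, OCCO
Why: Acid-catalysed ketalisation of the β-keto ester protects the future C2 carbonyl before any alkene is present, which avoids conjugate addition of the diol to an α-methylene ketone.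

Step 10
Reactants: 17 methyl 2-[2-(2-chloroethyl)-1,3-dioxolan-2-yl]acetate
Product: 21 methyl 2-[2-(2-chloroethyl)-1,3-dioxolan-2-yl]prop-2-enoate, via lithium enolate 18 (not isolated), via Mannich base 19 (not isolated), via trimethylammonium iodide 20 (not isolated)
Conditions: LiN(i-Pr)2, THF, −78 °C; [CH2=NMe2]I, −78 to 25 °C; then MeI, MeOH; then DBU, CH2Cl2, 25 °C
Reagents that add atoms: dimethyl(methylidene)ammonium iodide, C=[N+](C)C.[I-]
Why: α-Methylenation of an ester by Mannich reaction of its lithium enolate, N-methylation and elimination is well established, the enolate being kept at −78 °C so that the β-ketal oxygen is not expelled.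

Step 11
Reactants: 21 methyl 2-[2-(2-chloroethyl)-1,3-dioxolan-2-yl]prop-2-enoate
Product: 22 2-[2-(2-chloroethyl)-1,3-dioxolan-2-yl]prop-2-en-1-ol
Conditions: i-Bu2AlH (2.2 equiv), CH2Cl2, −78 °C
Reagents that add atoms: none
Why: 1,2-Reduction of an acrylate ester with i-Bu2AlH at low temperature gives the allylic alcohol and leaves the ketal and the primary chloride untouched.

Step 12
Reactants: 22 2-[2-(2-chloroethyl)-1,3-dioxolan-2-yl]prop-2-en-1-ol
Product: 23 tert-butyl({2-[2-(2-chloroethyl)-1,3-dioxolan-2-yl]prop-2-en-1-yl}oxy)dimethylsilane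
Conditions: TBSCl, imidazole, DMF, 25 °C
Reagents that add atoms: tert-butyl(chloro)dimethylsilane, CC(C)(C)[Si](C)(C)Cl
Why: Imidazole-promoted silylation gives an allylic silyl ether which, unlike an allylic ester, is not ionised by zerovalent palladium in step 18.

Step 13
Reactants: 23 tert-butyl({2-[2-(2-chloroethyl)-1,3-dioxolan-2-yl]prop-2-en-1-yl}oxy)dimethylsilane
Product: 24 tert-butyl({2-[2-(2-iodoethyl)-1,3-dioxolan-2-yl]prop-2-en-1-yl}oxy)dimethylsilane
Conditions: NaI, butan-2-one, 80 °C
Reagents that add atoms: sodium iodide, [Na+].[I-]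
Why: Finkelstein halide exchange (SN2, driven by precipitation of NaCl) turns the primary chloride into the iodide needed for magnesium insertion.

Step 14
Reactants: 12 (4R,5S)-4,5-dimethyl-4-(side chain)cyclohex-2-en-1-one; 24 tert-butyl({2-[2-(2-iodoethyl)-1,3-dioxolan-2-yl]prop-2-en-1-yl}oxy)dimethylsilane
Product: 26 trimethyl{[(4R,5S)-4,5-dimethyl-4-(side chain)-3-(tether)cyclohex-1-en-1-yl]oxy}silane, via alkylmagnesium iodide 25 (not isolated)
Conditions: Mg, THF, 25 °C; then CuBr·SMe2 (10 mol%), TMSCl, HMPA, 12, THF, −78 to −40 °C; Et3N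
Reagents that add atoms: chlorotrimethylsilane, C[Si](C)(C)Cl
Why: Copper-catalysed conjugate addition of an organomagnesium reagent accelerated by TMSCl and HMPA is the established way to alkylate a β-carbon next to a quaternary centre, and in situ silylation fixes the enolate on the C8a side; the new C4a centre is not assigned because it becomes sp2 in step 16.

Step 15
Reactants: 26 trimethyl{[(4R,5S)-4,5-dimethyl-4-(side chain)-3-(tether)cyclohex-1-en-1-yl]oxy}silane
Product: 28 (4R,5S)-2-hydroxy-4,5-dimethyl-4-(side chain)-3-(tether)cyclohexan-1-one, via silyloxy epoxide 27 (not isolated)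
Conditions: dimethyldioxirane (1.0 equiv), acetone/CH2Cl2, −78 °C; then K2CO3 (cat.), MeOH, 0 °C
Reagents that add atoms: dimethyldioxirane, CC1(C)OO1
Why: Rubottom oxidation, in which the silyl enol ether, by far the most electron-rich alkene present, is epoxidised selectively by one equivalent of oxidant at −78 °C and methanolysis opens the silyloxy epoxide to the C8a hydroxy ketone (C8a configuration of no consequence).

Step 16
Reactants: 28 (4R,5S)-2-hydroxy-4,5-dimethyl-4-(side chain)-3-(tether)cyclohexan-1-one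
Product: 30 (4R,5S)-2-hydroxy-4,5-dimethyl-4-(side chain)-3-(tether)cyclohex-2-en-1-one, via 1,2-dione 29 (not isolated)
Conditions: DMP, pyridine, CH2Cl2, 0 to 25 °C; then Et3N (cat.)
Reagents that add atoms: none
Why: Dess–Martin oxidation of the α-hydroxy ketone gives the 1,2-dione, which should enolise towards C4a to the tetrasubstituted, conjugated and hydrogen-bonded diosphenol, the more substituted tautomer being the favoured one for 3-alkylcyclohexane-1,2-diones.

Step 17
Reactants: 30 (4R,5S)-2-hydroxy-4,5-dimethyl-4-(side chain)-3-(tether)cyclohex-2-en-1-one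
Product: 31 (3R,4S)-3,4-dimethyl-6-oxo-3-(side chain)-2-(tether)cyclohex-1-en-1-yl trifluoromethanesulfonate
Conditions: Tf2O, pyridine, CH2Cl2, −78 to 0 °C
Reagents that add atoms: trifluoromethanesulfonic anhydride, O=S(=O)(OS(=O)(=O)C(F)(F)F)C(F)(F)F
Why: O-Sulfonylation of the diosphenol hydroxyl at low temperature, faster than tautomer interconversion, gives the C8a enol triflate, a standard electrophile class for palladium chemistry that is made without any electrophilic halogen and so spares the two isolated alkenes.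

Step 18
Reactants: 31 (3R,4S)-3,4-dimethyl-6-oxo-3-(side chain)-2-(tether)cyclohex-1-en-1-yl trifluoromethanesulfonate
Product: 32 (1S,5R,6S)-1-{[tert-butyl(dimethyl)silyl]oxymethyl}-1,5,6-trimethyl-5-(side chain)-3,4,6,7-tetrahydronaphthalene-2,8(1H,5H)-dione 2-(ethane-1,2-diyl ketal)
Conditions: Pd(OAc)2 (10 mol%), BINAP (12 mol%, used as whichever enantiomer delivers the 1S centre of 32), HCO2Na (3 equiv), DMF, 60 °C
Reagents that add atoms: none
Why: Proposed new method: zerovalent palladium formed from Pd(OAc)2 and BINAP adds oxidatively to the C8a–OTf bond to give a cationic alkenylpalladium species that keeps both phosphorus atoms bound, the tethered CH2=C(CH2OTBS) alkene inserts syn with C8a going to the internal carbon C1, and formate exchanges onto the neopentyl Pd–CH2, loses CO2 and delivers hydride so that reductive elimination leaves the C1 methyl group. The closest known reaction type is the enantioselective intramolecular reductive Heck cyclisation of aryl halides and triflates onto 1,1-disubstituted alkenes that builds methyl-bearing quaternary carbons, and enol triflates of cyclic 1,2-diones are established partners in ordinary Heck and cross-coupling chemistry; new is their combination in an enantioselective 6-exo closure. Ring A closes in the 6-exo-trig mode, and because the C2 dioxolane keeps the alkene out of conjugation, ring size and not alkene polarity decides against the 7-endo path. The new stereocentre C1 is set by enantioface selection of the prochiral alkene during insertion under control of the bisphosphine, since C5 lies across the flat C4a=C8a bond and is too remote to bias it. The step needs insertion to outrun direct hydride transfer to the alkenylpalladium, which the cis arrangement of C8a and the tether on the ring-B double bond favours, and it needs hydride capture to outrun rearrangement of the homoallylic alkylpalladium, which the lack of β-hydrogens and the excess of formate should secure. The side-chain alkene cannot compete because its addition to C8a would create a bridgehead double bond.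

Step 19
Reactants: 32 (1S,5R,6S)-1-{[tert-butyl(dimethyl)silyl]oxymethyl}-1,5,6-trimethyl-5-(side chain)-3,4,6,7-tetrahydronaphthalene-2,8(1H,5H)-dione 2-(ethane-1,2-diyl ketal)
Product: 34 [(1S,5R,6S)-1,5,6-trimethyl-2,8-dioxo-5-(side chain)-1,2,3,4,5,6,7,8-octahydronaphthalen-1-yl]methyl acetate 2-(ethane-1,2-diyl ketal), via primary alcohol 33 (not isolated)
Conditions: Bu4NF, THF, 0 to 25 °C; then Ac2O, Et3N, DMAP (cat.)
Reagents that add atoms: acetic anhydride, CC(=O)OC(C)=O
Why: Fluoride cleavage of the now neopentyl silyl ether and DMAP-catalysed acetylation in the same flask exchange the protecting group for the acetate while C2 is still a ketal, so no β-hydroxy ketone exists that could lose formaldehyde by retro-aldol reaction, and the trityl ether and ketal are inert to fluoride.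

Step 20
Reactants: 34 [(1S,5R,6S)-1,5,6-trimethyl-2,8-dioxo-5-(side chain)-1,2,3,4,5,6,7,8-octahydronaphthalen-1-yl]methyl acetate 2-(ethane-1,2-diyl ketal)
Product: 36 [(1S,5R,6R)-7-hydroxy-1,5,6-trimethyl-2,8-dioxo-5-(side chain)-1,2,3,4,5,6,7,8-octahydronaphthalen-1-yl]methyl acetate 2-(ethane-1,2-diyl ketal), via sodium enolate 35 (not isolated)
Conditions: NaN(SiMe3)2 (1.05 equiv), THF, −78 °C; 2-(benzenesulfonyl)-3-phenyloxaziridine, −78 °C; AcOH
Reagents that add atoms: 2-(benzenesulfonyl)-3-phenyloxaziridine, O=S(=O)(c1ccccc1)N1OC1c1ccccc1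
Why: Kinetic α′-deprotonation of the enone at C7 (C8a carries no hydrogen and the ketone is several pK units more acidic than the acetate) followed by electrophilic hydroxylation of the enolate with the N-sulfonyloxaziridine should give the C7 alcohol, whose configuration is of no consequence.

Step 21
Reactants: 36 [(1S,5R,6R)-7-hydroxy-1,5,6-trimethyl-2,8-dioxo-5-(side chain)-1,2,3,4,5,6,7,8-octahydronaphthalen-1-yl]methyl acetate 2-(ethane-1,2-diyl ketal)
Product: 38 [(1S,5S)-7-hydroxy-1,5,6-trimethyl-2,8-dioxo-5-(side chain)-1,2,3,4,5,8-hexahydronaphthalen-1-yl]methyl acetate 2-(ethane-1,2-diyl ketal), via 7,8-dione 37 (not isolated)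
Conditions: DMP, pyridine, CH2Cl2, 0 to 25 °C; then Et3N (cat.)
Reagents that add atoms: none
Why: Dess–Martin oxidation gives the C7,C8-dione, whose only enolisable hydrogen sits on C6, so tautomerisation can only produce the C6=C7 diosphenol of the target and at the same time erases the C6 stereocentre.

Step 22
Reactants: 38 [(1S,5S)-7-hydroxy-1,5,6-trimethyl-2,8-dioxo-5-(side chain)-1,2,3,4,5,8-hexahydronaphthalen-1-yl]methyl acetate 2-(ethane-1,2-diyl ketal)
Product: 39 [(1S,5S)-7-hydroxy-5-[(E)-5-hydroxy-3-methylpent-3-en-1-yl]-1,5,6-trimethyl-2,8-dioxo-1,2,3,4,5,8-hexahydronaphthalen-1-yl]methyl acetate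
Conditions: HCl (2 M aq.), THF, 0 to 25 °C
Reagents that add atoms: water, O
Why: Acid hydrolysis should remove the trityl ether (through the trityl cation) and the dioxolane (through the oxocarbenium ion) in one operation, the neopentyl acetate and the diosphenol being stable to dilute acid and the two quaternary stereocentres being unable to epimerise.

**Compound list**

1 | but-3-en-2-one | CC(=O)C=C | starting material
2 | 2-[(triisopropylsilyl)oxy]buta-1,3-diene | C=CC(=C)O[Si](C(C)C)(C(C)C)C(C)C | intermediate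
3 | (E)-2-methylbut-2-enal | C/C=C(\C)C=O | starting material
4 | (1S,6S)-1,6-dimethyl-4-[(triisopropylsilyl)oxy]cyclohex-3-ene-1-carbaldehyde | C[C@H]1CC(O[Si](C(C)C)(C(C)C)C(C)C)=CC[C@]1(C)C=O | intermediate
5 | {[(4R,5S)-4-ethenyl-4,5-dimethylcyclohex-1-en-1-yl]oxy}triisopropylsilane | C[C@H]1CC(O[Si](C(C)C)(C(C)C)C(C)C)=CC[C@]1(C)C=C | intermediate
6 | but-2-yn-1-ol | CC#CCO | starting material
7 | but-2-yn-1-yl trityl ether | CC#CCOC(c1ccccc1)(c1ccccc1)c1ccccc1 | intermediate
8 | chloro[(E)-4-(trityloxy)but-2-en-2-yl]bis(cyclopentadienyl)zirconium (not isolated) | C/C(=C\COC(c1ccccc1)(c1ccccc1)c1ccccc1)[Zr](Cl)(C1C=CC=C1)C1C=CC=C1 | intermediate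
9 | (E)-3-iodobut-2-en-1-yl trityl ether | C/C(I)=C\COC(c1ccccc1)(c1ccccc1)c1ccccc1 | intermediate
10 | 9-{2-[(1S,6S)-1,6-dimethyl-4-(triisopropylsilyloxy)cyclohex-3-en-1-yl]ethyl}-9-borabicyclo[3.3.1]nonane (not isolated) | C[C@H]1CC(O[Si](C(C)C)(C(C)C)C(C)C)=CC[C@]1(C)CCB1C2CCCC1CCC2 | intermediate
11 | triisopropyl{[(4S,5S)-4,5-dimethyl-4-(side chain)cyclohex-1-en-1-yl]oxy}silane | C[C@H]1CC(O[Si](C(C)C)(C(C)C)C(C)C)=CC[C@]1(C)CC/C(C)=C/COC(c1ccccc1)(c1ccccc1)c1ccccc1 | intermediate
12 | (4R,5S)-4,5-dimethyl-4-(side chain)cyclohex-2-en-1-one | C[C@H]1CC(=O)C=C[C@]1(C)CC/C(C)=C/COC(c1ccccc1)(c1ccccc1)c1ccccc1 | intermediate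
13 | 2,2-dimethyl-1,3-dioxane-4,6-dione | CC1(C)OC(=O)CC(=O)O1 | starting material
14 | 3-chloropropanoyl chloride | ClCCC(Cl)=O | starting material
15 | 5-(3-chloro-1-hydroxypropylidene)-2,2-dimethyl-1,3-dioxane-4,6-dione (not isolated) | CC1(C)OC(=O)C(=C(O)CCCl)C(=O)O1 | intermediate
16 | methyl 5-chloro-3-oxopentanoate | COC(=O)CC(=O)CCCl | intermediate
17 | methyl 2-[2-(2-chloroethyl)-1,3-dioxolan-2-yl]acetate | COC(=O)CC1(CCCl)OCCO1 | intermediate
18 | lithium enolate of 17 (not isolated) | COC(O[Li])=CC1(CCCl)OCCO1 | intermediate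
19 | methyl 2-[2-(2-chloroethyl)-1,3-dioxolan-2-yl]-3-(dimethylamino)propanoate (not isolated) | COC(=O)C(CN(C)C)C1(CCCl)OCCO1 | intermediate
20 | {2-[2-(2-chloroethyl)-1,3-dioxolan-2-yl]-3-methoxy-3-oxopropyl}trimethylammonium iodide (not isolated) | COC(=O)C(C[N+](C)(C)C)C1(CCCl)OCCO1.[I-] | intermediate
21 | methyl 2-[2-(2-chloroethyl)-1,3-dioxolan-2-yl]prop-2-enoate | COC(=O)C(=C)C1(CCCl)OCCO1 | intermediate
22 | 2-[2-(2-chloroethyl)-1,3-dioxolan-2-yl]prop-2-en-1-ol | OCC(=C)C1(CCCl)OCCO1 | intermediate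
23 | tert-butyl({2-[2-(2-chloroethyl)-1,3-dioxolan-2-yl]prop-2-en-1-yl}oxy)dimethylsilane | CC(C)(C)[Si](C)(C)OCC(=C)C1(CCCl)OCCO1 | intermediate
24 | tert-butyl({2-[2-(2-iodoethyl)-1,3-dioxolan-2-yl]prop-2-en-1-yl}oxy)dimethylsilane | CC(C)(C)[Si](C)(C)OCC(=C)C1(CCI)OCCO1 | intermediate
25 | iodo{2-[2-(3-{[tert-butyl(dimethyl)silyl]oxy}prop-1-en-2-yl)-1,3-dioxolan-2-yl]ethyl}magnesium (not isolated) | CC(C)(C)[Si](C)(C)OCC(=C)C1(CC[Mg]I)OCCO1 | intermediate
26 | trimethyl{[(4R,5S)-4,5-dimethyl-4-(side chain)-3-(tether)cyclohex-1-en-1-yl]oxy}silane (C4a not assigned) | C[C@H]1CC(O[Si](C)(C)C)=CC(CCC2(OCCO2)C(=C)CO[Si](C)(C)C(C)(C)C)[C@]1(C)CC/C(C)=C/COC(c1ccccc1)(c1ccccc1)c1ccccc1 | intermediate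
27 | C8,C8a-epoxide of 26 bearing OSiMe3 on C8 (not isolated; C4a, C8, C8a not assigned) | C[C@H]1CC2(O[Si](C)(C)C)OC2C(CCC3(OCCO3)C(=C)CO[Si](C)(C)C(C)(C)C)[C@]1(C)CC/C(C)=C/COC(c1ccccc1)(c1ccccc1)c1ccccc1 | intermediate
28 | (4R,5S)-2-hydroxy-4,5-dimethyl-4-(side chain)-3-(tether)cyclohexan-1-one (C4a, C8a not assigned) | C[C@H]1CC(=O)C(O)C(CCC2(OCCO2)C(=C)CO[Si](C)(C)C(C)(C)C)[C@]1(C)CC/C(C)=C/COC(c1ccccc1)(c1ccccc1)c1ccccc1 | intermediate
29 | (4R,5S)-4,5-dimethyl-4-(side chain)-3-(tether)cyclohexane-1,2-dione (not isolated; C4a not assigned) | C[C@H]1CC(=O)C(=O)C(CCC2(OCCO2)C(=C)CO[Si](C)(C)C(C)(C)C)[C@]1(C)CC/C(C)=C/COC(c1ccccc1)(c1ccccc1)c1ccccc1 | intermediate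
30 | (4R,5S)-2-hydroxy-4,5-dimethyl-4-(side chain)-3-(tether)cyclohex-2-en-1-one | C[C@H]1CC(=O)C(O)=C(CCC2(OCCO2)C(=C)CO[Si](C)(C)C(C)(C)C)[C@]1(C)CC/C(C)=C/COC(c1ccccc1)(c1ccccc1)c1ccccc1 | intermediate
31 | (3R,4S)-3,4-dimethyl-6-oxo-3-(side chain)-2-(tether)cyclohex-1-en-1-yl trifluoromethanesulfonate | C[C@H]1CC(=O)C(OS(=O)(=O)C(F)(F)F)=C(CCC2(OCCO2)C(=C)CO[Si](C)(C)C(C)(C)C)[C@]1(C)CC/C(C)=C/COC(c1ccccc1)(c1ccccc1)c1ccccc1 | intermediate
32 | (1S,5R,6S)-1-{[tert-butyl(dimethyl)silyl]oxymethyl}-1,5,6-trimethyl-5-(side chain)-3,4,6,7-tetrahydronaphthalene-2,8(1H,5H)-dione 2-(ethane-1,2-diyl ketal) | CC(C)(C)[Si](C)(C)OC[C@@]1(C)C2(OCCO2)CCC2=C1C(=O)C[C@H](C)[C@@]2(C)CC/C(C)=C/COC(c1ccccc1)(c1ccccc1)c1ccccc1 | intermediate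
33 | (1S,5R,6S)-1-(hydroxymethyl)-1,5,6-trimethyl-5-(side chain)-3,4,6,7-tetrahydronaphthalene-2,8(1H,5H)-dione 2-(ethane-1,2-diyl ketal) (not isolated) | OC[C@@]1(C)C2(OCCO2)CCC2=C1C(=O)C[C@H](C)[C@@]2(C)CC/C(C)=C/COC(c1ccccc1)(c1ccccc1)c1ccccc1 | intermediate
34 | [(1S,5R,6S)-1,5,6-trimethyl-2,8-dioxo-5-(side chain)-1,2,3,4,5,6,7,8-octahydronaphthalen-1-yl]methyl acetate 2-(ethane-1,2-diyl ketal) | CC(=O)OC[C@@]1(C)C2(OCCO2)CCC2=C1C(=O)C[C@H](C)[C@@]2(C)CC/C(C)=C/COC(c1ccccc1)(c1ccccc1)c1ccccc1 | intermediate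
35 | sodium C7=C8 enolate of 34 (not isolated) | CC(=O)OC[C@@]1(C)C2(OCCO2)CCC2=C1C(O[Na])=C[C@H](C)[C@@]2(C)CC/C(C)=C/COC(c1ccccc1)(c1ccccc1)c1ccccc1 | intermediate
36 | [(1S,5R,6R)-7-hydroxy-1,5,6-trimethyl-2,8-dioxo-5-(side chain)-1,2,3,4,5,6,7,8-octahydronaphthalen-1-yl]methyl acetate 2-(ethane-1,2-diyl ketal) (C7 not assigned) | CC(=O)OC[C@@]1(C)C2(OCCO2)CCC2=C1C(=O)C(O)[C@H](C)[C@@]2(C)CC/C(C)=C/COC(c1ccccc1)(c1ccccc1)c1ccccc1 | intermediate
37 | [(1S,5R,6R)-1,5,6-trimethyl-2,7,8-trioxo-5-(side chain)-1,2,3,4,5,6,7,8-octahydronaphthalen-1-yl]methyl acetate 2-(ethane-1,2-diyl ketal) (not isolated) | CC(=O)OC[C@@]1(C)C2(OCCO2)CCC2=C1C(=O)C(=O)[C@H](C)[C@@]2(C)CC/C(C)=C/COC(c1ccccc1)(c1ccccc1)c1ccccc1 | intermediate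
38 | [(1S,5S)-7-hydroxy-1,5,6-trimethyl-2,8-dioxo-5-(side chain)-1,2,3,4,5,8-hexahydronaphthalen-1-yl]methyl acetate 2-(ethane-1,2-diyl ketal) | CC(=O)OC[C@@]1(C)C2(OCCO2)CCC2=C1C(=O)C(O)=C(C)[C@@]2(C)CC/C(C)=C/COC(c1ccccc1)(c1ccccc1)c1ccccc1 | intermediate
39 | [(1S,5S)-7-hydroxy-5-[(E)-5-hydroxy-3-methylpent-3-en-1-yl]-1,5,6-trimethyl-2,8-dioxo-1,2,3,4,5,8-hexahydronaphthalen-1-yl]methyl acetate | CC(=O)OC[C@@]1(C)C(=O)CCC2=C1C(=O)C(O)=C(C)[C@@]2(C)CC/C(C)=C/CO | target

**Step count**

Total: 22 steps. Longest linear sequence: 15 steps (steps 8 to 13, then 14 to 22, from 13 and 14 to 39); the ring-B line (steps 1, 2, 3, 6, 7, then 14 to 22) has 14.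

**Steps most likely to fail**

1. Step 18 (carries the new-method label). Formate may transfer hydride to the alkenylpalladium before the alkene has inserted, which would give the simple C8a–H enone, or the ligand may discriminate poorly between the alkene faces.
   Fallback, from 31 back to 32: no hydride donor is present during ring closure, and the extra carbon is removed afterwards. Triflate 31 would be cyclised under carbon monoxide (Pd(OAc)2, the BINAP enantiomer that delivers the 1S centre, Et3N, CO at 1 atm, MeOH/DMF, 60 °C). Carbopalladation terminated by alkoxycarbonylation of a neopentyl alkylpalladium is an established cascade for alkenyl and aryl triflates and halides. It should give the C1-(methoxycarbonylmethyl) compound F1. Saponification (LiOH, THF/H2O) would give the carboxylic acid F2. Conversion into the N-acyloxypyridine-2-thione F3 (N-hydroxypyridine-2-thione, DCC) and photolysis with t-BuSH (Barton decarboxylation) would turn CH2CO2H into the C1 methyl group and rejoin the route at 32.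

2. Step 14. The organomagnesium/copper reagent may fail to add to C4a, which is flanked by the quaternary C5, with 1,2-addition, enolisation of 12 or decay of the organomagnesium reagent taking over.
   Fallback, from 12 and 24 back to 28: no preformed organometallic is used. A nickel-catalysed reductive conjugate addition of iodide 24 to enone 12 (NiCl2(dme), 2,9-dimethyl-1,10-phenanthroline, Mn, Et3SiCl, DMF, 25 °C) is a known cross-electrophile method that delivers silyl enol ethers regiospecifically. It should give the triethylsilyl enol ether F4. Oxidation as in step 15 (dimethyldioxirane, then K2CO3/MeOH) through the triethylsilyloxy epoxide F5 returns to 28.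

3. Step 2. The trisubstituted enal is a sluggish dienophile; forcing the reaction may erode facial selectivity, and the absolute configuration of the whole route rests on this step.
   Fallback, from 2 and 3 back to 4: resolution replaces asymmetric catalysis. The cycloaddition is run with an achiral Lewis acid (Me2AlCl, CH2Cl2, −78 °C) to give racemic 4, which contains the mirror-image aldehyde F6. Condensation with (1R,2R)-N,N′-dimethyl-1,2-diphenylethane-1,2-diamine (molecular sieves, CH2Cl2) gives the imidazolidine F7 from 4 and the diastereomeric imidazolidine F8 from F6. The two are separated by chromatography, and F7 is hydrolysed on wet silica gel with oxalic acid to return enantiopure 4.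

Further compounds
F1 | step 18 | methyl 2-[(1S,5R,6S)-1-{[tert-butyl(dimethyl)silyl]oxymethyl}-5,6-dimethyl-2,8-dioxo-5-(side chain)-1,2,3,4,5,6,7,8-octahydronaphthalen-1-yl]acetate 2-(ethane-1,2-diyl ketal) | CC(C)(C)[Si](C)(C)OC[C@@]1(CC(=O)OC)C2(OCCO2)CCC2=C1C(=O)C[C@H](C)[C@@]2(C)CC/C(C)=C/COC(c1ccccc1)(c1ccccc1)c1ccccc1
F2 | step 18 | carboxylic acid corresponding to F1 | CC(C)(C)[Si](C)(C)OC[C@@]1(CC(=O)O)C2(OCCO2)CCC2=C1C(=O)C[C@H](C)[C@@]2(C)CC/C(C)=C/COC(c1ccccc1)(c1ccccc1)c1ccccc1
F3 | step 18 | 2-thioxopyridin-1(2H)-yl ester of F2 | CC(C)(C)[Si](C)(C)OC[C@@]1(CC(=O)ON3C=CC=CC3=S)C2(OCCO2)CCC2=C1C(=O)C[C@H](C)[C@@]2(C)CC/C(C)=C/COC(c1ccccc1)(c1ccccc1)c1ccccc1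
F4 | step 14 | triethyl{[(4R,5S)-4,5-dimethyl-4-(side chain)-3-(tether)cyclohex-1-en-1-yl]oxy}silane (C4a not assigned) | C[C@H]1CC(O[Si](CC)(CC)CC)=CC(CCC2(OCCO2)C(=C)CO[Si](C)(C)C(C)(C)C)[C@]1(C)CC/C(C)=C/COC(c1ccccc1)(c1ccccc1)c1ccccc1
F5 | step 14 | C8,C8a-epoxide of F4 bearing OSiEt3 on C8 | C[C@H]1CC2(O[Si](CC)(CC)CC)OC2C(CCC3(OCCO3)C(=C)CO[Si](C)(C)C(C)(C)C)[C@]1(C)CC/C(C)=C/COC(c1ccccc1)(c1ccccc1)c1ccccc1
F6 | step 2 | (1R,6R)-1,6-dimethyl-4-[(triisopropylsilyl)oxy]cyclohex-3-ene-1-carbaldehyde (the enantiomer of 4, present in the racemate) | C[C@@H]1CC(O[Si](C(C)C)(C(C)C)C(C)C)=CC[C@@]1(C)C=O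
F7 | step 2 | (4R,5R)-2-[(1S,6S)-1,6-dimethyl-4-(triisopropylsilyloxy)cyclohex-3-en-1-yl]-1,3-dimethyl-4,5-diphenylimidazolidine | C[C@H]1CC(O[Si](C(C)C)(C(C)C)C(C)C)=CC[C@]1(C)C1N(C)[C@H](c2ccccc2)[C@@H](c2ccccc2)N1C
F8 | step 2 | (4R,5R)-2-[(1R,6R)-1,6-dimethyl-4-(triisopropylsilyloxy)cyclohex-3-en-1-yl]-1,3-dimethyl-4,5-diphenylimidazolidine | C[C@@H]1CC(O[Si](C(C)C)(C(C)C)C(C)C)=CC[C@@]1(C)C1N(C)[C@H](c2ccccc2)[C@@H](c2ccccc2)N1C
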